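The route rests on cutting the ring-B side chain between C5 and C6 (counted from ring B), where C6 stands γ to the C9 carbonyl of the 2,6-dihydroxyphenyl ketone. C6, C7 and C8 are therefore carried as the three-membered ring of cyclopropyl 2,6-dimethoxyphenyl ketone. A nickel-catalysed reductive ring-opening cross-coupling with the primary halide at C5 of the fully assembled biaryl (chain A already complete) forms the C5–C6 bond, opens the ring and delivers the C9 ketone and the saturated C6–C8 segment in one operation. The precursors are a 5-chloropentyl biaryl and an acylcyclopropane; all eight phenols travel as methyl ethers and are released last.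

Key step: step 9

Remark on the chemistry: ring A is the 2,3-dihydroxy-5-alkylphenyl ring and ring B the 4,5-dihydroxy-2-alkylphenyl ring. Chain carbons are counted from the arene (C1 benzylic, C9 carbonyl). The target has no stereocentre, and the biaryl axis, with only one hydroxyl and one alkyl ortho substituent, is taken as freely rotating, so no stereocontrol is required.

Step 1
Reactants: 1 1,3-dimethoxybenzene; 2 N-methoxy-N-methylcyclopropanecarboxamide
Product: 4 cyclopropyl(2,6-dimethoxyphenyl)methanone, via 2,6-dimethoxyphenyllithium 3 (not isolated)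
Conditions: n-BuLi, THF, 0 °C to rt; then 2, −78 °C to 0 °C; aq. NH4Cl
Reagents that add atoms: none
Why: Directed ortho-metalation at C2 of 1 (flanked by both methoxy groups) followed by Weinreb ketone synthesis should stop at the ketone, because the chelated tetrahedral adduct collapses only on work-up.

Step 2
Reactants: 5 1-(2,6-dimethoxyphenyl)ethan-1-one; 6 7-bromohept-1-ene
Product: 8 1-(2,6-dimethoxyphenyl)non-8-en-1-one, via lithium enolate 7 (not isolated)
Conditions: LDA, THF, −78 °C; then 6, DMPU, −78 °C to rt
Reagents that add atoms: none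
Why: Kinetic deprotonation of the methyl ketone and SN2 alkylation of the lithium enolate with a primary bromide (enolate alkylation) should give the mono-alkylated ketone, the hindered carbonyl being unable to self-condense.

Step 3
Reactants: 9 4-bromo-1,2-dimethoxybenzene; 10 5-chloropent-1-ene
Product: 12 4-(5-chloropentyl)-1,2-dimethoxybenzene, via B-(5-chloropentyl)-9-BBN 11 (not isolated)
Conditions: 10, 9-BBN, THF, 0 °C to rt; then 9, Pd(dppf)Cl2 (cat.), aq. K3PO4, THF/DMF, 60 °C
Reagents that add atoms: none
Why: Anti-Markovnikov hydroboration of the terminal alkene with 9-BBN and B-alkyl Suzuki–Miyaura coupling with the aryl bromide should leave the primary alkyl chloride untouched, since Pd(dppf) does not insert into unactivated C(sp3)–Cl bonds.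

Step 4
Reactants: 12 4-(5-chloropentyl)-1,2-dimethoxybenzene
Product: 13 1-bromo-2-(5-chloropentyl)-4,5-dimethoxybenzene
Conditions: NBS, MeCN, 0 °C to rt, dark
Reagents that add atoms: N-bromosuccinimide, O=C1CCC(=O)N1Br
Why: Electrophilic aromatic bromination should occur para to a methoxy group and ortho to the alkyl chain, the other free sites being either flanked by two substituents or not para to an oxygen.

Step 5
Reactants: 14 4-bromo-2-methoxyphenol
Product: 15 4-bromo-2-iodo-6-methoxyphenol
Conditions: NIS, p-TsOH (cat.), MeCN, rt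
Reagents that add atoms: N-iodosuccinimide, O=C1CCC(=O)N1I
Why: Electrophilic aromatic iodination of the phenol should take the only free position ortho to the hydroxyl group, the para position being occupied by bromine.

Step 6
Reactants: 15 4-bromo-2-iodo-6-methoxyphenol
Product: 16 5-bromo-1-iodo-2,3-dimethoxybenzene
Conditions: MeI, K2CO3, acetone, reflux
Reagents that add atoms: iodomethane, CI
Why: Williamson O-methylation of the phenoxide caps the last free phenol so that all oxygens are uniform methyl ethers.

Step 7
Reactants: 13 1-bromo-2-(5-chloropentyl)-4,5-dimethoxybenzene; 16 5-bromo-1-iodo-2,3-dimethoxybenzene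
Product: 19 5-bromo-2'-(5-chloropentyl)-2,3,4',5'-tetramethoxy-1,1'-biphenyl, via aryllithium 17 (not isolated), via arylzinc chloride 18 (not isolated)
Conditions: 13, n-BuLi, THF, −78 °C; ZnCl2, −78 °C to rt; then 16, Pd(PPh3)4 (cat.), THF, rt to 50 °C
Reagents that add atoms: none
Why: Bromine–lithium exchange at −78 °C (faster than any attack on the primary chloride), transmetalation to zinc and Negishi coupling should join the rings at the C–I bond only, because oxidative addition of Pd(0) to an aryl iodide far outpaces that to an aryl bromide.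

Step 8
Reactants: 8 1-(2,6-dimethoxyphenyl)non-8-en-1-one; 19 5-bromo-2'-(5-chloropentyl)-2,3,4',5'-tetramethoxy-1,1'-biphenyl
Product: 21 9-[2'-(5-chloropentyl)-2,3,4',5'-tetramethoxy-[1,1'-biphenyl]-5-yl]-1-(2,6-dimethoxyphenyl)nonan-1-one, via B-alkyl-9-BBN 20 (not isolated)
Conditions: 8, 9-BBN, THF, 0 °C to rt; then 19, Pd(dppf)Cl2 (cat.), aq. K3PO4, THF/DMF, 60 °C
Reagents that add atoms: none
Why: 9-BBN should hydroborate the terminal alkene of 8 faster than it reduces the doubly ortho-substituted aryl ketone, and the primary alkylborane then undergoes B-alkyl Suzuki–Miyaura coupling at the unhindered aryl bromide of 19.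

Step 9
Reactants: 21 9-[2'-(5-chloropentyl)-2,3,4',5'-tetramethoxy-[1,1'-biphenyl]-5-yl]-1-(2,6-dimethoxyphenyl)nonan-1-one; 4 cyclopropyl(2,6-dimethoxyphenyl)methanone
Product: 24 9,9'-(2,3,4',5'-tetramethoxy-[1,1'-biphenyl]-5,2'-diyl)bis[1-(2,6-dimethoxyphenyl)nonan-1-one], via alkyl iodide 22 (not isolated), via zinc enolate 23 (not isolated)
Conditions: 4 (2 equiv), NiBr2·glyme (10 mol%), 4,4'-dimethyl-2,2'-bipyridine (12 mol%), Zn, NaI, DMA, 50 °C; then 1 M HCl
Reagents that add atoms: none
Why: Zinc-reduced bipyridine–nickel(0) inserts into a C(acyl-bearing)–CH2 bond of the acylcyclopropane of 4, aided by Lewis-acid coordination of the carbonyl, to give a γ-nickel enolate whose oxygen passes to zinc, while the primary iodide 22, formed from chloride 21 by in-flask halide exchange, is turned by low-valent nickel into the C5 radical that is captured at nickel, and C(sp3)–C(sp3) reductive elimination forms the C5–C6 bond. The zinc enolate 23 is protonated on work-up, so the C9 ketone and the methylenes C6–C8 appear in their final oxidation state without any redox or protecting-group adjustment. The closest known reaction type is the nickel-catalysed reductive ring-opening γ-alkylation of aryl cyclopropyl ketones with unactivated primary alkyl halides (cross-electrophile coupling with iodide exchange for chlorides). No ring is closed and no stereocentre is formed, and because the two ring CH2 groups of 4 are equivalent the ring opening has no regiochemical issue. The step needs cross- over homo-coupling, which the different activation modes of the two electrophiles (two-electron C–C insertion for 4, halogen abstraction for 22) and an excess of 4 should secure, and chemoselectivity over the second aryl ketone of 21, which lacks the strained ring and should be inert. The main risk is that the 2,6-dimethoxyaryl ketone is twisted out of conjugation and so less activated than a simple aryl cyclopropyl ketone, although its ortho-methoxy groups may assist Lewis-acid chelation.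

Step 10
Reactants: 24 9,9'-(2,3,4',5'-tetramethoxy-[1,1'-biphenyl]-5,2'-diyl)bis[1-(2,6-dimethoxyphenyl)nonan-1-one]
Product: 25 9,9'-(2,3,4',5'-tetrahydroxy-[1,1'-biphenyl]-5,2'-diyl)bis[1-(2,6-dihydroxyphenyl)nonan-1-one] (CNP0305015.0)
Conditions: BBr3 (excess), CH2Cl2, −78 °C to rt; ice-water quench under argon
Reagents that add atoms: none
Why: Boron tribromide complexes each ether oxygen and bromide removes the methyl group by SN2 (Lewis-acid ether cleavage), the ortho-acyl methoxy groups being assisted by chelation, and aqueous work-up frees the eight phenols.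

Compound list
1 | 1,3-dimethoxybenzene | COc1cccc(OC)c1 | starting material
2 | N-methoxy-N-methylcyclopropanecarboxamide | CON(C)C(=O)C1CC1 | starting material
3 | 2,6-dimethoxyphenyllithium | [Li]c1c(OC)cccc1OC | intermediate
4 | cyclopropyl(2,6-dimethoxyphenyl)methanone | COc1cccc(OC)c1C(=O)C1CC1 | intermediate
5 | 1-(2,6-dimethoxyphenyl)ethan-1-one | COc1cccc(OC)c1C(C)=O | starting material
6 | 7-bromohept-1-ene | C=CCCCCCBr | starting material
7 | lithium enolate of 5 (lithium 1-(2,6-dimethoxyphenyl)ethen-1-olate) | [Li]OC(=C)c1c(OC)cccc1OC | intermediate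
8 | 1-(2,6-dimethoxyphenyl)non-8-en-1-one | C=CCCCCCCC(=O)c1c(OC)cccc1OC | intermediate
9 | 4-bromo-1,2-dimethoxybenzene | COc1ccc(Br)cc1OC | starting material
10 | 5-chloropent-1-ene | C=CCCCCl | starting material
11 | 9-(5-chloropentyl)-9-borabicyclo[3.3.1]nonane | ClCCCCCB1C2CCCC1CCC2 | intermediate
12 | 4-(5-chloropentyl)-1,2-dimethoxybenzene | COc1ccc(CCCCCCl)cc1OC | intermediate
13 | 1-bromo-2-(5-chloropentyl)-4,5-dimethoxybenzene | COc1cc(Br)c(CCCCCCl)cc1OC | intermediate
14 | 4-bromo-2-methoxyphenol | COc1cc(Br)ccc1O | starting material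
15 | 4-bromo-2-iodo-6-methoxyphenol | COc1cc(Br)cc(I)c1O | intermediate
16 | 5-bromo-1-iodo-2,3-dimethoxybenzene | COc1cc(Br)cc(I)c1OC | intermediate
17 | [2-(5-chloropentyl)-4,5-dimethoxyphenyl]lithium | [Li]c1cc(OC)c(OC)cc1CCCCCCl | intermediate
18 | [2-(5-chloropentyl)-4,5-dimethoxyphenyl]zinc chloride | Cl[Zn]c1cc(OC)c(OC)cc1CCCCCCl | intermediate
19 | 5-bromo-2'-(5-chloropentyl)-2,3,4',5'-tetramethoxy-1,1'-biphenyl | COc1cc(Br)cc(-c2cc(OC)c(OC)cc2CCCCCCl)c1OC | intermediate
20 | 9-[9-(2,6-dimethoxyphenyl)-9-oxononyl]-9-borabicyclo[3.3.1]nonane | O=C(CCCCCCCCB1C2CCCC1CCC2)c1c(OC)cccc1OC | intermediate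
21 | 9-[2'-(5-chloropentyl)-2,3,4',5'-tetramethoxy-[1,1'-biphenyl]-5-yl]-1-(2,6-dimethoxyphenyl)nonan-1-one | COc1cc(CCCCCCCCC(=O)c2c(OC)cccc2OC)cc(-c2cc(OC)c(OC)cc2CCCCCCl)c1OC | intermediate
22 | 9-[2'-(5-iodopentyl)-2,3,4',5'-tetramethoxy-[1,1'-biphenyl]-5-yl]-1-(2,6-dimethoxyphenyl)nonan-1-one | COc1cc(CCCCCCCCC(=O)c2c(OC)cccc2OC)cc(-c2cc(OC)c(OC)cc2CCCCCI)c1OC | intermediate
23 | iodozinc (Z)-enolate of 24 at the ring-B chain ketone (C8=C9–O–ZnI) | COc1cc(CCCCCCCCC(=O)c2c(OC)cccc2OC)cc(-c2cc(OC)c(OC)cc2CCCCCCC/C=C(\O[Zn]I)c2c(OC)cccc2OC)c1OC | intermediate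
24 | 9,9'-(2,3,4',5'-tetramethoxy-[1,1'-biphenyl]-5,2'-diyl)bis[1-(2,6-dimethoxyphenyl)nonan-1-one] | COc1cc(CCCCCCCCC(=O)c2c(OC)cccc2OC)cc(-c2cc(OC)c(OC)cc2CCCCCCCCC(=O)c2c(OC)cccc2OC)c1OC | intermediate
25 | 9,9'-(2,3,4',5'-tetrahydroxy-[1,1'-biphenyl]-5,2'-diyl)bis[1-(2,6-dihydroxyphenyl)nonan-1-one] | O=C(CCCCCCCCc1cc(O)c(O)c(-c2cc(O)c(O)cc2CCCCCCCCC(=O)c2c(O)cccc2O)c1)c1c(O)cccc1O | target

Total step count: 10. Longest linear sequence: 6 steps (3, 4, 7, 8, 9, 10).

Steps most likely to fail

Step 9. The twisted 2,6-dimethoxyaryl ketone may resist C–C insertion at nickel, so that reductive homocoupling or hydrodehalogenation of the alkyl halide outruns cross-coupling. The fallback sets out from 21 and 4 and returns at 24, replacing the cross-electrophile ring opening by a palladium-catalysed alkyl–alkyl Negishi coupling across the same C5–C6 bond. Compound 21 would be converted with NaI in refluxing acetone into the iodide 22, isolated this time. Compound 4 would be opened with HBr in acetic acid at rt to 4-bromo-1-(2,6-dimethoxyphenyl)butan-1-one F1. Zinc insertion (Zn dust, LiCl, THF, 50 °C) should turn this into [4-(2,6-dimethoxyphenyl)-4-oxobutyl]zinc bromide F2. Coupling of F2 with 22 (Pd2(dba)3, tricyclopentylphosphine, N-methylimidazole, THF/NMP, 80 °C) should give 24.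

Step 10. Eightfold ether cleavage may stall at the methoxy groups that remain ortho to each ketone after the first chelation-assisted cleavage, and long exposure of the liberated catechols to BBr3/HBr invites oxidative degradation. The fallback sets out from 24 and returns at 25 by a staged unmasking. BCl3 (CH2Cl2, −78 to 0 °C) should first remove only one chelated methyl group beside each carbonyl, giving 9,9'-(2,3,4',5'-tetramethoxy-[1,1'-biphenyl]-5,2'-diyl)bis[1-(2-hydroxy-6-methoxyphenyl)nonan-1-one] F3. The remaining six ethers would then be cleaved by hard-acid/soft-nucleophile dealkylation (AlCl3, ethanethiol, CH2Cl2, 0 °C to rt) to give 25.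

Step 8. 9-BBN may reduce the ketone of 8 in competition with hydroboration, or the alkylborane may transmetalate sluggishly and be lost by protodeboronation. The fallback sets out from 5 and 19 and returns at 21 by aryl–alkyl cross-electrophile coupling instead of organoboron chemistry. The enolate of 5 (LDA, THF, −78 °C) would be alkylated with excess 1,7-dibromoheptane to give 9-bromo-1-(2,6-dimethoxyphenyl)nonan-1-one F4. Nickel-catalysed reductive coupling of F4 with aryl bromide 19 (NiBr2·glyme, 4,4'-di-tert-butyl-2,2'-bipyridine, Zn, DMA, 60 °C, no iodide additive so that the alkyl chloride stays intact) should give 21.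

Further compounds
F1 | step 9 | 4-bromo-1-(2,6-dimethoxyphenyl)butan-1-one | O=C(CCCBr)c1c(OC)cccc1OC
F2 | step 9 | [4-(2,6-dimethoxyphenyl)-4-oxobutyl]zinc bromide | O=C(CCC[Zn]Br)c1c(OC)cccc1OC
F3 | step 10 | 9,9'-(2,3,4',5'-tetramethoxy-[1,1'-biphenyl]-5,2'-diyl)bis[1-(2-hydroxy-6-methoxyphenyl)nonan-1-one] | COc1cc(CCCCCCCCC(=O)c2c(O)cccc2OC)cc(-c2cc(OC)c(OC)cc2CCCCCCCCC(=O)c2c(O)cccc2OC)c1OC
F4 | step 8 | 9-bromo-1-(2,6-dimethoxyphenyl)nonan-1-one | O=C(CCCCCCCCBr)c1c(OC)cccc1OC
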